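**Plan**

- Retrosynthesis: the C8–OH bond is cut first (C8–O back to C8–B, C8–Br and C8–H). Ring C is then opened at three bonds at once: O1–C8a, C4a–C4 and O1–C2.
- This leaves a 3,4,5-trimethoxybenzyne (ring A) and 3-(3,4,5-trimethoxyphenyl)propiolic acid (ring B with C2, C3, C4 and O1).
- Enabling feature: O1 on C8a and the C4 carbonyl on C4a are ortho neighbours on ring A, and the C5 methoxy group sits beside C4a. An aryne spanning C4a–C8a is therefore polarised to take oxygen at C8a and carbon at C4a.
- Forward: ring A is made as an ortho-silylaryl triflate, ring B arrives intact with the alkynoic acid, and ring C (the pyranone) closes in the aryne step. C8 is then brominated, borylated and oxidised.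
- Stereochemistry: the target has no stereocentre and no stereogenic double bond, so nothing has to be set.

Key step: step 5

Assumption: the C8 oxygen is introduced after the annulation, because an aryne flanked by alkoxy groups on both sides would lose the polarisation that fixes the regiochemistry; 3,4,5-trimethoxyphenol and 5-ethynyl-1,2,3-trimethoxybenzene are taken as purchasable.

**Route**

Step 1
Reactants: 1 3,4,5-trimethoxyphenol
Product: 2 2-bromo-3,4,5-trimethoxyphenol
Conditions: NBS (1.0 equiv), CH2Cl2, −78 °C → 0 °C
Reagents that add atoms: N-bromosuccinimide, O=C1CCC(=O)N1Br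
Why: Electrophilic aromatic bromination of a strongly activated phenol whose two free positions are equivalent by symmetry and both ortho to OH, so one equivalent of NBS at low temperature should stop at the single monobromide.

Step 2
Reactants: 2 2-bromo-3,4,5-trimethoxyphenol
Product: 3 (2-bromo-3,4,5-trimethoxyphenoxy)trimethylsilane
Conditions: HMDS, THF, 70 °C; volatiles removed, crude used directly
Reagents that add atoms: hexamethyldisilazane, C[Si](C)(C)N[Si](C)(C)C
Why: O-silylation of a phenol with HMDS runs under neutral conditions with ammonia as the only by-product, so the moisture-sensitive silyl ether can be carried on without purification.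

Step 3
Reactants: 3 (2-bromo-3,4,5-trimethoxyphenoxy)trimethylsilane
Product: 6 3,4,5-trimethoxy-2-(trimethylsilyl)phenyl trifluoromethanesulfonate, via aryllithium 4 (not isolated), via lithium phenoxide 5 (not isolated)
Conditions: n-BuLi, THF, −100 °C; then Tf2O, −100 °C → rt
Reagents that add atoms: trifluoromethanesulfonic anhydride, O=S(=O)(OS(=O)(=O)C(F)(F)F)C(F)(F)F
Why: Bromine–lithium exchange gives aryllithium 4, which undergoes the anionic 1,3-silyl shift from oxygen to carbon (retro-Brook rearrangement) to phenoxide 5, and O-triflation of that phenoxide is the standard entry to ortho-silylaryl triflates.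

Step 4
Reactants: 7 5-ethynyl-1,2,3-trimethoxybenzene
Product: 10 3-(3,4,5-trimethoxyphenyl)propiolic acid, via lithium acetylide 8 (not isolated), via lithium carboxylate 9 (not isolated)
Conditions: n-BuLi, THF, −78 °C; CO2 (dry gas), −78 °C → 0 °C; aq HCl, 0 °C
Reagents that add atoms: carbon dioxide, O=C=O
Why: Deprotonation of a terminal alkyne and carboxylation of the lithium acetylide with CO2 is a standard preparation of arylpropiolic acids, and cold acidic work-up should avoid decarboxylation.

Step 5
Reactants: 6 3,4,5-trimethoxy-2-(trimethylsilyl)phenyl trifluoromethanesulfonate; 10 3-(3,4,5-trimethoxyphenyl)propiolic acid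
Product: 14 5,6,7,3',4',5'-hexamethoxyflavone, via cesium carboxylate 11 (not isolated), via aryne 12 (not isolated), via ynone phenoxide 13 (not isolated)
Conditions: 6 (1.5 equiv), CsF (4 equiv), THF, sealed tube, 125 °C
Reagents that add atoms: none
Why: CsF converts acid 10 into carboxylate 11 and, by attack of fluoride on silicon with loss of triflate, releases 3,4,5-trimethoxybenzyne 12 from 6. The carboxylate oxygen adds to the aryne carbon remote from the flanking methoxy group (the future C8a), because the inductively withdrawing C5-OMe distorts the triple bond and stabilises the developing aryl anion on the adjacent carbon (the future C4a); this regioselectivity is the one the step needs and the substituent pattern of 6 secures it. The aryl anion then attacks the neighbouring ester carbonyl in a 4-exo-trig sense and the strained benzoxetene alkoxide opens to ortho-ynoyl phenoxide 13, a formal aryne insertion into the C–O bond of a carboxylic acid that is known to continue to flavones with arylpropiolic acids. Phenoxide 13 closes ring C by 6-endo-dig oxa-Michael addition to the ynone β-carbon, forming O1–C2, and protonation at C3 gives the pyranone; 5-exo-dig closure to an aurone is disfavoured because the β-carbon is the electrophilic site of the conjugated ynone. Hot aprotic conditions with excess CsF are chosen so that acyl transfer outruns simple proton quench of the aryl anion, which would stop at the aryl propiolate ester. No stereocentre is formed.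

Step 6
Reactants: 14 5,6,7,3',4',5'-hexamethoxyflavone
Product: 15 8-bromo-5,6,7,3',4',5'-hexamethoxyflavone
Conditions: NBS (1.05 equiv), DMF, 0 °C → rt, dark
Reagents that add atoms: N-bromosuccinimide, O=C1CCC(=O)N1Br
Why: Electrophilic aromatic bromination should go to C8, the only C–H of ring A, which is activated by the ortho C7-OMe, the ortho ring oxygen and the para C5-OMe, whereas the ring B positions are deactivated by conjugation with the electron-poor C2 of the pyranone.

Step 7
Reactants: 15 8-bromo-5,6,7,3',4',5'-hexamethoxyflavone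
Product: 16 5,6,7,3',4',5'-hexamethoxy-8-(4,4,5,5-tetramethyl-1,3,2-dioxaborolan-2-yl)flavone
Conditions: B2pin2, Pd2(dba)3 (cat.), XPhos, KOAc, 1,4-dioxane, 100 °C
Reagents that add atoms: bis(pinacolato)diboron, CC1(C)OB(OC1(C)C)B1OC(C)(C)C(C)(C)O1
Why: Miyaura borylation, in which zerovalent palladium carrying the bulky electron-rich XPhos ligand inserts into the hindered, electron-rich C8–Br bond and acetate mediates transmetalation with B2pin2, while the ketone and methyl ethers are inert.

Step 8
Reactants: 16 5,6,7,3',4',5'-hexamethoxy-8-(4,4,5,5-tetramethyl-1,3,2-dioxaborolan-2-yl)flavone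
Product: 17 8-hydroxy-5,6,7,3',4',5'-hexamethoxyflavone
Conditions: 30% aq H2O2, aq NaOH, THF, 0 °C; aq Na2S2O3, then aq NH4Cl
Reagents that add atoms: hydrogen peroxide, OO
Why: Oxidation of an arylboronate, in which hydroperoxide adds to boron, the aryl group shifts from boron to oxygen and the borate ester hydrolyses to the phenol; brief cold treatment should spare the pyranone and avoid over-oxidation of the electron-rich phenol.

**Compound list**

1 | 3,4,5-trimethoxyphenol | COc1cc(O)cc(OC)c1OC | starting material
2 | 2-bromo-3,4,5-trimethoxyphenol | Oc1cc(OC)c(OC)c(OC)c1Br | intermediate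
3 | (2-bromo-3,4,5-trimethoxyphenoxy)trimethylsilane | C[Si](C)(C)Oc1cc(OC)c(OC)c(OC)c1Br | intermediate
4 | [2,3,4-trimethoxy-6-(trimethylsilyloxy)phenyl]lithium | [Li]c1c(O[Si](C)(C)C)cc(OC)c(OC)c1OC | intermediate
5 | lithium 3,4,5-trimethoxy-2-(trimethylsilyl)phenoxide | [Li+].[O-]c1cc(OC)c(OC)c(OC)c1[Si](C)(C)C | intermediate
6 | 3,4,5-trimethoxy-2-(trimethylsilyl)phenyl trifluoromethanesulfonate | COc1cc(OS(=O)(=O)C(F)(F)F)c([Si](C)(C)C)c(OC)c1OC | intermediate
7 | 5-ethynyl-1,2,3-trimethoxybenzene | C#Cc1cc(OC)c(OC)c(OC)c1 | starting material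
8 | lithium (3,4,5-trimethoxyphenyl)acetylide | [Li]C#Cc1cc(OC)c(OC)c(OC)c1 | intermediate
9 | lithium 3-(3,4,5-trimethoxyphenyl)propiolate | [Li+].[O-]C(=O)C#Cc1cc(OC)c(OC)c(OC)c1 | intermediate
10 | 3-(3,4,5-trimethoxyphenyl)propiolic acid | OC(=O)C#Cc1cc(OC)c(OC)c(OC)c1 | intermediate
11 | cesium 3-(3,4,5-trimethoxyphenyl)propiolate | [Cs+].[O-]C(=O)C#Cc1cc(OC)c(OC)c(OC)c1 | intermediate
12 | 3,4,5-trimethoxybenzyne (1,2-didehydro-3,4,5-trimethoxybenzene) | COC1=CC#CC(OC)=C1OC | intermediate
13 | cesium 3,4,5-trimethoxy-2-[3-(3,4,5-trimethoxyphenyl)propioloyl]phenoxide | [Cs+].[O-]c1cc(OC)c(OC)c(OC)c1C(=O)C#Cc1cc(OC)c(OC)c(OC)c1 | intermediate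
14 | 5,6,7,3',4',5'-hexamethoxyflavone [5,6,7-trimethoxy-2-(3,4,5-trimethoxyphenyl)-4H-chromen-4-one] | COc1cc(-c2cc(=O)c3c(OC)c(OC)c(OC)cc3o2)cc(OC)c1OC | intermediate
15 | 8-bromo-5,6,7,3',4',5'-hexamethoxyflavone | COc1cc(-c2cc(=O)c3c(OC)c(OC)c(OC)c(Br)c3o2)cc(OC)c1OC | intermediate
16 | 5,6,7,3',4',5'-hexamethoxy-8-(4,4,5,5-tetramethyl-1,3,2-dioxaborolan-2-yl)flavone | COc1cc(-c2cc(=O)c3c(OC)c(OC)c(OC)c(B4OC(C)(C)C(C)(C)O4)c3o2)cc(OC)c1OC | intermediate
17 | 8-hydroxy-5,6,7,3',4',5'-hexamethoxyflavone | COc1cc(-c2cc(=O)c3c(OC)c(OC)c(OC)c(O)c3o2)cc(OC)c1OC | target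

**Step count**

Total: 8 steps. Longest linear sequence: 7 steps (steps 1, 2, 3, 5, 6, 7, 8); step 4 is the one-step side branch.

**Steps most likely to fail, with fallbacks**

Step 5. The aryl anion may be protonated before it transfers the acyl group, so that the sequence stops at O-arylation. The propiolate may also decarboxylate at 125 °C, or the aryne addition may lose its regiochemical bias. In that case ring C would be built by the classical chalcone route. Setting out from phenol 1, C-acetylation ortho to the hydroxyl group with AcOH and BF3·OEt2 at 90 °C (Friedel–Crafts/Fries acylation) should give 1-(6-hydroxy-2,3,4-trimethoxyphenyl)ethan-1-one F1. Claisen–Schmidt condensation of this ketone with commercial 3,4,5-trimethoxybenzaldehyde (KOH, EtOH, rt) should give (E)-1-(6-hydroxy-2,3,4-trimethoxyphenyl)-3-(3,4,5-trimethoxyphenyl)prop-2-en-1-one F2. Oxidative cyclisation with catalytic I2 in DMSO at 130 °C should then deliver flavone 14, where the route resumes at step 6.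

Step 6. Site selectivity may be poor, with competing bromination of ring B or of C3, or over-bromination. The fallback raises the nucleophilicity of C8 before halogenation. Setting out from flavone 14, BCl3 in CH2Cl2 at 0 °C should cleave only the C5 methyl ether, which is chelated to the C4 carbonyl, to give 5-hydroxy-6,7,3',4',5'-pentamethoxyflavone F3. The free phenol para to C8 should then direct NBS (DMF, 0 °C) to that position, giving 8-bromo-5-hydroxy-6,7,3',4',5'-pentamethoxyflavone F4. Re-methylation of the C5 phenol with MeI and K2CO3 in acetone at reflux returns to bromide 15, and the route continues with step 7.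

Step 7. Oxidative addition into the doubly ortho-substituted, electron-rich C8–Br bond may be sluggish, so that protodebromination overtakes borylation. The fallback forms the C–O bond directly instead of going through boron. Setting out from bromide 15, palladium-catalysed C–O coupling with (E)-benzaldoxime as a hydroxide surrogate (Pd2(dba)3, tBuBrettPhos, Cs2CO3, DMF, 80 °C) should give (E)-benzaldehyde O-[5,6,7-trimethoxy-4-oxo-2-(3,4,5-trimethoxyphenyl)-4H-chromen-8-yl]oxime F5. Under the same basic conditions this should fragment to benzonitrile and the phenoxide, so that acidic work-up gives target 17 directly and step 8 is not needed.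

**Further compounds**

F1 | step 5 | 1-(6-hydroxy-2,3,4-trimethoxyphenyl)ethan-1-one | CC(=O)c1c(O)cc(OC)c(OC)c1OC
F2 | step 5 | (E)-1-(6-hydroxy-2,3,4-trimethoxyphenyl)-3-(3,4,5-trimethoxyphenyl)prop-2-en-1-one | COc1cc(/C=C/C(=O)c2c(O)cc(OC)c(OC)c2OC)cc(OC)c1OC
F3 | step 6 | 5-hydroxy-6,7,3',4',5'-pentamethoxyflavone | COc1cc(-c2cc(=O)c3c(O)c(OC)c(OC)cc3o2)cc(OC)c1OC
F4 | step 6 | 8-bromo-5-hydroxy-6,7,3',4',5'-pentamethoxyflavone | COc1cc(-c2cc(=O)c3c(O)c(OC)c(OC)c(Br)c3o2)cc(OC)c1OC
F5 | step 7 | (E)-benzaldehyde O-[5,6,7-trimethoxy-4-oxo-2-(3,4,5-trimethoxyphenyl)-4H-chromen-8-yl]oxime | COc1cc(-c2cc(=O)c3c(OC)c(OC)c(OC)c(O/N=C/c4ccccc4)c3o2)cc(OC)c1OC
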